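## Retrosynthetic overview
- The target is a constitutional isomer (C23H32O3) of the furan-2-yl ester of 3-farnesylbut-3-enoic acid, so the last step is a pure isomerisation.
- The carbocycle, the γ-lactone and a temporary oxa-bridge form together in an intramolecular furan Diels–Alder reaction. Acid-triggered opening of the bridge then gives the enone.
- The furan-2-yl ester comes from the acid and furan-2(5H)-one by O-acylation of the dienolate.
- The acid comes from farnesyl bromide and CH2=C(Bpin)CH2CO2Et by alkenyl–allyl coupling. These come from farnesol and ethyl buta-2,3-dienoate.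
- C3a is fixed when a chiral acid opens one of two interconverting cycloadducts. C7a follows from the final ketonisation to the cis-fused ring system.

In step 6 whichever TRIP enantiomer opens the (3aR,5R,7aS) cycloadduct faster is used.

"Farnesyl" means (2E,6E)-3,7,11-trimethyldodeca-2,6,10-trien-1-yl throughout.

## Route

Step 1
Reactants: 1 (2E,6E)-farnesol
Product: 2 (2E,6E)-farnesyl bromide
Conditions: PBr3 (0.4 equiv), Et2O, 0 °C, 30 min
Reagents that add atoms: phosphorus tribromide BrP(Br)Br
Why: SN2-type bromination of the primary allylic alcohol through its phosphite ester at 0 °C leaves both E double bonds untouched and creates no stereocentre.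

Step 2
Reactants: 3 ethyl buta-2,3-dienoate
Product: 4 ethyl 3-(4,4,5,5-tetramethyl-1,3,2-dioxaborolan-2-yl)but-3-enoate
Conditions: B2pin2 (1.05 equiv), CuCl (5 mol%), Xantphos (5 mol%), NaOt-Bu (10 mol%), MeOH (2 equiv), THF, −20 to 0 °C
Reagents that add atoms: bis(pinacolato)diboron CC1(C)OB(OC1(C)C)B1OC(C)(C)C(C)(C)O1
Why: Copper-catalysed conjugate borylation (borylcupration) of the allenoate puts boron on the central carbon, and kinetic protonation of the copper enolate at the α-carbon by methanol leaves the 1,1-disubstituted β,γ-alkene, with no stereocentre formed.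

Step 3
Reactants: 2 (2E,6E)-farnesyl bromide; 4 ethyl 3-(4,4,5,5-tetramethyl-1,3,2-dioxaborolan-2-yl)but-3-enoate
Product: 5 ethyl (5E,9E)-6,10,14-trimethyl-3-methylidenepentadeca-5,9,13-trienoate
Conditions: Pd(PPh3)4 (3 mol%), CsF (2.5 equiv), THF, 45 °C
Reagents that add atoms: none
Why: In this Suzuki–Miyaura alkenyl–allyl coupling zerovalent palladium ionises the allylic bromide to the syn π-allyl complex and the fluoride-activated alkenylboronate is delivered to the unhindered primary terminus, so the E geometry and the skipped diene are kept and no stereocentre is formed.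

Step 4
Reactants: 5 ethyl (5E,9E)-6,10,14-trimethyl-3-methylidenepentadeca-5,9,13-trienoate
Product: 7 (5E,9E)-6,10,14-trimethyl-3-methylidenepentadeca-5,9,13-trienoic acid, via lithium carboxylate 6 (not isolated)
Conditions: LiOH (1.5 equiv), THF/H2O 3:1, 0 °C; then 1 M HCl to pH 3, 0 °C
Reagents that add atoms: lithium hydroxide [Li+].[OH-]
Why: Saponification at 0 °C is faster than γ-deprotonation, so the ester is cleaved without moving the 1,1-disubstituted alkene into conjugation, and brief cold acidification frees the acid with no stereocentre involved.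

Step 5
Reactants: 7 (5E,9E)-6,10,14-trimethyl-3-methylidenepentadeca-5,9,13-trienoic acid; 8 furan-2(5H)-one
Product: 11 furan-2-yl (5E,9E)-6,10,14-trimethyl-3-methylidenepentadeca-5,9,13-trienoate, via acid chloride 9 (not isolated), via sodium furan-2-olate 10 (not isolated)
Conditions: 7, Me2C=C(Cl)NMe2 (1.1 equiv), CH2Cl2, 0 °C; separately 8 added slowly to NaN(SiMe3)2 (1.0 equiv), THF/DMPU, −78 °C; then 9 added, −78 to −40 °C
Reagents that add atoms: 1-chloro-N,N,2-trimethylprop-1-en-1-amine CC(C)=C(Cl)N(C)C (chlorine of 9); sodium bis(trimethylsilyl)amide C[Si](C)(C)[N-][Si](C)(C)C.[Na+] (sodium of 10)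
Why: This is O-acylation of a preformed butenolide dienolate, the reaction type used for furan-2-yl carbonates and 2-acyloxyfurans, in which the hard sodium furan-2-olate attacks at oxygen the acid chloride made under neutral conditions (no HCl near the polyene, no amine that could form a ketene) to give the aromatic enol ester, with no stereocentre formed.

Step 6
Reactants: 11 furan-2-yl (5E,9E)-6,10,14-trimethyl-3-methylidenepentadeca-5,9,13-trienoate
Product: 14 (3aR,7aR)-3a-farnesyl-3a,7a-dihydro-1-benzofuran-2,5(3H,4H)-dione, via oxa-bridged cycloadduct 12 (not isolated), via dienol 13 (not isolated)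
Conditions: TRIP [3,3'-bis(2,4,6-triisopropylphenyl)-1,1'-binaphthyl-2,2'-diyl hydrogen phosphate] (10 mol%, enantiomer giving 3aR), 4 Å MS, BHT (5 mol%), PhMe (0.01 M), 105 °C, 48 h
Reagents that add atoms: none
Why: Proposed new method: an intramolecular Diels–Alder reaction of the 2-acyloxyfuran joins the oxygen-bearing furan carbon to the internal alkene carbon and the free α-carbon to the CH2 terminus, which makes the carbocycle, the lactone and an oxa-bridge at once; the two mirror-image adducts interconvert through achiral 11 by retro-cycloaddition because an acyloxy-substituted bridgehead ketal does not open readily on its own; the chiral phosphoric acid ionises the C7a–O bridge bond of one adduct faster (a dynamic kinetic resolution that fixes C3a as R); loss of the C5 proton gives dienol 13, which cannot aromatise at the quaternary carbon and ketonises by protonation at C7a to the more stable cis-fused enone (C7a R); the closest known reaction types are the thermal cycloaddition, bridge-opening and hydrogen-shift cascade of 2-amidofurans carrying unactivated 1,1-disubstituted alkenes, and kinetic resolutions that rest on chiral-phosphate-controlled acetal ionisation.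

## Compound list
1 | (2E,6E)-farnesol | CC(C)=CCC/C(C)=C/CC/C(C)=C/CO | starting material
2 | (2E,6E)-farnesyl bromide | CC(C)=CCC/C(C)=C/CC/C(C)=C/CBr | intermediate
3 | ethyl buta-2,3-dienoate | C=C=CC(=O)OCC | starting material
4 | ethyl 3-(4,4,5,5-tetramethyl-1,3,2-dioxaborolan-2-yl)but-3-enoate | C=C(CC(=O)OCC)B1OC(C)(C)C(C)(C)O1 | intermediate
5 | ethyl (5E,9E)-6,10,14-trimethyl-3-methylidenepentadeca-5,9,13-trienoate | CC(C)=CCC/C(C)=C/CC/C(C)=C/CC(=C)CC(=O)OCC | intermediate
6 | lithium (5E,9E)-6,10,14-trimethyl-3-methylidenepentadeca-5,9,13-trienoate | CC(C)=CCC/C(C)=C/CC/C(C)=C/CC(=C)CC(=O)[O-].[Li+] | intermediate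
7 | (5E,9E)-6,10,14-trimethyl-3-methylidenepentadeca-5,9,13-trienoic acid | CC(C)=CCC/C(C)=C/CC/C(C)=C/CC(=C)CC(=O)O | intermediate
8 | furan-2(5H)-one | O=C1C=CCO1 | starting material
9 | (5E,9E)-6,10,14-trimethyl-3-methylidenepentadeca-5,9,13-trienoyl chloride | CC(C)=CCC/C(C)=C/CC/C(C)=C/CC(=C)CC(=O)Cl | intermediate
10 | sodium furan-2-olate | [Na+].[O-]c1ccco1 | intermediate
11 | furan-2-yl (5E,9E)-6,10,14-trimethyl-3-methylidenepentadeca-5,9,13-trienoate | CC(C)=CCC/C(C)=C/CC/C(C)=C/CC(=C)CC(=O)Oc1ccco1 | intermediate
12 | (3aR,5R,7aS)-3a-farnesyl-3a,4,5,7a-tetrahydro-5,7a-epoxy-1-benzofuran-2(3H)-one | CC(C)=CCC/C(C)=C/CC/C(C)=C/C[C@]12C[C@@H]3C=C[C@@]1(OC(=O)C2)O3 | intermediate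
13 | (3aR)-3a-farnesyl-5-hydroxy-3a,4-dihydro-1-benzofuran-2(3H)-one | CC(C)=CCC/C(C)=C/CC/C(C)=C/C[C@]12CC(O)=CC=C1OC(=O)C2 | intermediate
14 | (3aR,7aR)-3a-farnesyl-3a,7a-dihydro-1-benzofuran-2,5(3H,4H)-dione | CC(C)=CCC/C(C)=C/CC/C(C)=C/C[C@]12CC(=O)C=C[C@H]1OC(=O)C2 | target

## Summary
Total step count: 6.
Longest linear sequence: 5 steps (1 → 2 → 5 → 7 → 11 → 14).

## Steps most likely to fail

**Step 6.**
- The failure modes are these: the cycloaddition equilibrium may lie too far on the side of 11, the ester tether may disfavour the reactive conformer, an uncatalysed opening may erode the ee, or the acyl group may migrate to the C5 oxygen.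
- The fallback sets out from 2 and comes back at 14. It gives up the cycloaddition and closes the carbocycle onto a preformed butenolide.
- Commercial 4-bromofuran-2(5H)-one is borylated (B2pin2, PdCl2(dppf), KOAc, dioxane, 80 °C) to 4-(4,4,5,5-tetramethyl-1,3,2-dioxaborolan-2-yl)furan-2(5H)-one F1.
- Coupling with 2 (Pd(PPh3)4, CsF, THF) gives 4-farnesylfuran-2(5H)-one F2.
- With but-3-yn-2-one and the trifluoroacetate salt of 9-amino-9-deoxy-epi-quinidine in toluene, the butenolide adds through its γ-carbon to the ynone. This gives 4-farnesyl-5-[(Z)-3-oxobut-1-enyl]furan-2(5H)-one F3, whose C5 centre epimerises freely.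
- The enamine formed from the methyl ketone and the chiral amine then closes the six-membered ring by Michael addition to C4, in a dynamic kinetic resolution, and delivers 14.

**Step 5.**
- The failure modes are C-acylation of the ambident dienolate, self-condensation of 8, or ketene formation from 9.
- The fallback sets out from 7 and comes back at 11. It avoids any strong base by pairing a silyl dienol ether with an acyl fluoride.
- Acid 7 is converted with cyanuric fluoride and pyridine (CH2Cl2, 0 °C) into (5E,9E)-6,10,14-trimethyl-3-methylidenepentadeca-5,9,13-trienoyl fluoride F4.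
- This is stirred with commercial 2-(trimethylsilyloxy)furan and catalytic tetrabutylammonium difluorotriphenylsilicate (THF, −40 °C). The furan-2-olate is released only in catalytic amounts and is acylated at oxygen, driven by formation of the Si–F bond, to give 11.

**Step 3.**
- The failure modes are protodeboronation of 4 or base-induced migration of the β,γ-alkene.
- The fallback sets out from 1 and 3 and comes back at 5. It couples two electrophiles reductively, so no boron reagent and no basic activator is needed.
- Allenoate 3 takes up HBr (LiBr, AcOH, MeCN, 60 °C) to give ethyl 3-bromobut-3-enoate F5.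
- Alcohol 1 is acetylated (Ac2O, pyridine) to (2E,6E)-farnesyl acetate F6.
- NiCl2(dme) (5 mol%), 4,4'-di-tert-butyl-2,2'-bipyridine and zinc dust in THF/DMA then join the alkenyl bromide to the primary terminus of the allyl acetate to give 5.

## Further compounds
F1 | step 6 | 4-(4,4,5,5-tetramethyl-1,3,2-dioxaborolan-2-yl)furan-2(5H)-one | O=C1C=C(B2OC(C)(C)C(C)(C)O2)CO1
F2 | step 6 | 4-farnesylfuran-2(5H)-one | CC(C)=CCC/C(C)=C/CC/C(C)=C/CC1=CC(=O)OC1
F3 | step 6 | 4-farnesyl-5-[(Z)-3-oxobut-1-enyl]furan-2(5H)-one (C5 configurationally labile) | CC(C)=CCC/C(C)=C/CC/C(C)=C/CC1=CC(=O)OC1/C=C\C(C)=O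
F4 | step 5 | (5E,9E)-6,10,14-trimethyl-3-methylidenepentadeca-5,9,13-trienoyl fluoride | CC(C)=CCC/C(C)=C/CC/C(C)=C/CC(=C)CC(F)=O
F5 | step 3 | ethyl 3-bromobut-3-enoate | C=C(Br)CC(=O)OCC
F6 | step 3 | (2E,6E)-farnesyl acetate | CC(C)=CCC/C(C)=C/CC/C(C)=C/COC(C)=O
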